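**Remark on conventions and assumptions:** briarane numbering is used throughout (C1 quaternary, C2–C9 chain, C10, C11–C14 cyclohexene, C15 = Me on C1, C16 = CH2O on C5, C17/C18/C19 = lactone CH/Me/C=O, C20 = Me on C11). Compounds 14, 23 and 27 are assumed purchasable; 23 is otherwise one asymmetric hydrogenation from 4-methylfuran-2(5H)-one.

## Retrosynthetic overview

1. Target ⇐ desilylation and ring-closing metathesis (C3=C4) of triacetate diene 39; the ten-membered ring is closed last.
2. γ-Lactone and C7–C9 triad ⇐ aldol of an α-alkoxy-butyrolactone enolate (C8) with the C9 aldehyde 22, opening of that lactone by a dienyllithium (C6–C7), chelation-controlled reduction (C7) and oxidative re-lactonisation at C19.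
3. Cyclohexene ⇐ key step on acid 13. The enabling feature is the 1,4-relationship across the C1–C10 bond between the C11 methyl ketone and C14, which sits as an α-oxy carboxylic acid inside a temporary 1,3-dioxan-4-one ring (O14–C14–C1–C2). A two-carbon vinylphosphonium unit (C12–C13) is stitched between C14 and C11.
4. Quaternary C1 and C10 ⇐ dianionic Ireland–Claisen rearrangement of an L-malate ester; the malate carbinol (C14) relays its configuration and is then erased and reset in the key step.
5. Ring order: temporary dioxanone → cyclohexene → γ-lactone → ten-membered ring.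

Key step: step 9

## Route

Step 1
Reactants: 1 (Z)-but-2-ene-1,4-diol
Product: 2 (Z)-4-[(tert-butyldimethylsilyl)oxy]but-2-en-1-ol
Conditions: NaH (1.0 equiv), THF, 0 °C; TBSCl, 0 °C → rt
Reagents that add atoms: tert-butyldimethylsilyl chloride, CC(C)(C)[Si](C)(C)Cl
Why: Monosilylation of a symmetrical diol through its mono-sodium alkoxide (Williamson-type O-silylation) should stop at the mono-ether; no stereocentre is formed and the Z alkene is untouched.

Step 2
Reactants: 3 (S)-malic acid
Product: 5 (S)-4-(benzyloxy)-3-hydroxy-4-oxobutanoic acid, via trifluoroacetyl malic anhydride 4 (not isolated)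
Conditions: (CF3CO)2O, 0 °C → rt; evaporate; BnOH, rt
Reagents that add atoms: benzyl alcohol, OCc1ccccc1
Why: Cyclic anhydride formation and regioselective alcoholysis at the more electrophilic carbonyl next to the acyloxy group should give the 1-monoester (the trifluoroacetate is lost by alcoholysis) and leave the future C2 carboxyl free; the stereocentre is not touched.

Step 3
Reactants: 5 (S)-4-(benzyloxy)-3-hydroxy-4-oxobutanoic acid; 2 (Z)-4-[(tert-butyldimethylsilyl)oxy]but-2-en-1-ol
Product: 6 1-benzyl 4-[(Z)-4-(TBSO)but-2-en-1-yl] (S)-2-hydroxybutanedioate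
Conditions: EDC·HCl, DMAP (cat.), CH2Cl2, 0 °C → rt
Reagents that add atoms: none
Why: Steglich carbodiimide esterification of the free carboxyl with the primary allylic alcohol, which should outcompete the hindered secondary hydroxyl of the α-hydroxy ester.

Step 4
Reactants: 6 1-benzyl 4-[(Z)-4-(TBSO)but-2-en-1-yl] (S)-2-hydroxybutanedioate
Product: 8 1-benzyl 4-[(Z)-4-(TBSO)but-2-en-1-yl] (2S,3R)-2-hydroxy-3-methylbutanedioate, via dilithium alkoxide enolate 7 (not isolated)
Conditions: LiHMDS (2.2 equiv), THF, −78 → −40 °C; MeI, −78 → −40 °C; aq. NH4Cl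
Reagents that add atoms: iodomethane, CI
Why: Fráter–Seebach alkylation, in which the lithium-chelated alkoxide enolate is methylated anti to the carbinol substituent to give the anti (2S,3R) product; the temperature stays below that of the ester-enolate Claisen rearrangement.

Step 5
Reactants: 8 1-benzyl 4-[(Z)-4-(TBSO)but-2-en-1-yl] (2S,3R)-2-hydroxy-3-methylbutanedioate
Product: 10 (2R,3S)-4-(benzyloxy)-2-[(2S)-1-(TBSO)but-3-en-2-yl]-3-hydroxy-2-methyl-4-oxobutanoic acid, via dilithium alkoxide enolate 9 (not isolated)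
Conditions: LiHMDS (2.5 equiv), THF, −78 → 40 °C; aq. HCl
Reagents that add atoms: none
Why: Dianionic Ireland–Claisen [3,3] rearrangement, in which chelation fixes the enolate geometry (C14 cis to OLi) and the Z-allyl unit reacts through a chair on the face anti to the carbinol substituent, so that the C14 carbinol relays its configuration to the quaternary C1 (R) and to C10 (S).

Step 6
Reactants: 10 (2R,3S)-4-(benzyloxy)-2-[(2S)-1-(TBSO)but-3-en-2-yl]-3-hydroxy-2-methyl-4-oxobutanoic acid
Product: 11 benzyl 2-tert-butyl-5-[(2S)-1-(TBSO)but-3-en-2-yl]-5-methyl-6-oxo-1,3-dioxane-4-carboxylate (tert-butyl, ester and butenyl branch equatorial, methyl axial)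
Conditions: t-BuCHO, CSA (cat.), benzene, Dean–Stark reflux
Reagents that add atoms: pivalaldehyde, CC(C)(C)C=O
Why: Seebach-type acetalisation of a β-hydroxy acid to a 2-tert-butyl-1,3-dioxan-4-one, where thermodynamic control should place tert-butyl equatorial, cis to the ester and trans to the C10 branch.

Step 7
Reactants: 11 benzyl dioxanone carboxylate with the C10 vinyl branch
Product: 12 benzyl 2-tert-butyl-5-[(2S)-1-(TBSO)-3-oxobutan-2-yl]-5-methyl-6-oxo-1,3-dioxane-4-carboxylate
Conditions: PdCl2 (10 mol%), CuCl, O2 (1 atm), DMF/H2O 7:1, rt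
Reagents that add atoms: water, O
Why: Tsuji–Wacker oxidation should give the Markovnikov methyl ketone (C11) from the monosubstituted alkene; acid and hydroxyl are masked so no oxypalladative lactonisation competes, and C10 is not epimerised under these near-neutral conditions.

Step 8
Reactants: 12 benzyl ester methyl ketone
Product: 13 2-tert-butyl-5-[(2S)-1-(TBSO)-3-oxobutan-2-yl]-5-methyl-6-oxo-1,3-dioxane-4-carboxylic acid
Conditions: H2 (1 atm), 10% Pd/C, EtOAc, rt
Reagents that add atoms: none
Why: Hydrogenolysis of the benzyl ester; no alkene is left in the molecule and ketone, silyl ether and acylal are inert.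

Step 9
Reactants: 13 dioxanone carboxylic acid methyl ketone; 14 vinyltriphenylphosphonium bromide
Product: 16 cis-fused 2-tert-butyl-1,3-dioxan-4-one/cyclohexene bicycle (C11=C12 alkene, C10 CH2OTBS, C14 S), via phosphonium ylide 15 (not isolated)
Conditions: Ir[dF(CF3)ppy]2(dtbbpy)PF6 (2 mol%), Cs2CO3 (1.1 equiv), DMSO/MeCN, blue LEDs, rt; then 50 °C
Reagents that add atoms: none
Why: Proposed new method: the carboxylate of 13 is oxidised by the excited Ir(III) photocatalyst and loses CO2 to give the C14 α-oxy radical, which adds to the β-carbon of 14 (C13–C14 bond); the α-phosphonio radical is reduced by Ir(II) to ylide 15, whose C12 attacks the C11 methyl ketone, and Wittig collapse forms C11=C12, so the whole is a redox-neutral radical–polar crossover version of the Schweizer vinylphosphonium annulation. The closest known reactions are the intermolecular photoredox three-component olefination of carboxylic acids, vinylphosphonium salts and aldehydes and the classical Schweizer annulation of ketone-bearing stabilised carbanions. The cyclohexene is closed by 6-exo-trig attack of the ylide carbon on the ketone carbonyl followed by oxaphosphetane cycloreversion, which fixes the alkene at C11=C12 with no regioisomer possible. The only new stereocentre, C14, is set in the radical step: the radical sits in the chair dioxanone (tert-butyl and C10 branch equatorial, C15 methyl axial) and should be attacked axially, anti to the axial methyl and with overlap to the ring-oxygen lone pair, which puts C13 cis to the C10 branch and gives 14S. The step is stereoconvergent, since both C14 epimers of the acid give the same radical, and it needs chemoselectivity of the ylide for the ketone over the acylal carbonyl, which the higher electrophilicity of the ketone and the strain of the alternative bridged ring should secure.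

Step 10
Reactants: 16 dioxanone/cyclohexene bicycle
Product: 18 1-[(1R,2S,6S)-2-(TBSO-methyl)-6-hydroxy-1,3-dimethylcyclohex-3-en-1-yl]prop-2-en-1-one, via bromomagnesium hemiketal 17 (not isolated)
Conditions: CH2=CHMgBr (1.3 equiv), THF, −78 → −40 °C; AcOH/THF quench at −78 °C
Reagents that add atoms: vinylmagnesium bromide, C=C[Mg]Br
Why: Mono-addition of a Grignard reagent to a lactone-type carbonyl, where the tetrahedral magnesium hemiketal should persist at low temperature and collapse only on quench to the C2 vinyl ketone, pivalaldehyde and the free C14 hydroxyl; the enone is taken on at once to avoid oxa-Michael closure.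

Step 11
Reactants: 18 β-hydroxy vinyl ketone
Product: 19 (1S)-1-[(1R,2S,6S)-2-(TBSO-methyl)-6-hydroxy-1,3-dimethylcyclohex-3-en-1-yl]prop-2-en-1-ol
Conditions: Me4NBH(OAc)3, MeCN/AcOH 1:1, −30 °C
Reagents that add atoms: none
Why: Evans–Saksena hydroxyl-directed reduction, with intramolecular hydride delivery from the C14-bound acyloxyborohydride through a chair that keeps the vinyl group and C13 equatorial, should give the 1,3-anti diol (2S) by 1,2-reduction only.

Step 12
Reactants: 19 anti-1,3-diol
Product: 20 acetonide of 19 (2,2-dimethyl-1,3-dioxane across O2 and O14)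
Conditions: 2,2-dimethoxypropane, PPTS (cat.), CH2Cl2, rt
Reagents that add atoms: 2,2-dimethoxypropane, COC(C)(C)OC
Why: Acid-catalysed transketalisation ties O2 and O14 in a 1,3-dioxane that tolerates fluoride, oxidants, enolates and organolithiums.

Step 13
Reactants: 20 acetonide TBS ether
Product: 21 acetonide primary alcohol (C9–OH)
Conditions: TBAF, THF, 0 °C → rt
Reagents that add atoms: none
Why: Fluoride-mediated cleavage of the primary silyl ether; acetonide and alkenes are inert.

Step 14
Reactants: 21 acetonide primary alcohol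
Product: 22 acetonide C9 aldehyde
Conditions: Dess–Martin periodinane, NaHCO3, CH2Cl2, 0 °C
Reagents that add atoms: none
Why: Buffered Dess–Martin oxidation should give the aldehyde without epimerising or conjugating the allylic C10 centre; the aldehyde is used at once.

Step 15
Reactants: 23 (R)-4-methyldihydrofuran-2(3H)-one
Product: 25 (3R,4S)-3-hydroxy-4-methyldihydrofuran-2(3H)-one, via lithium enolate 24 (not isolated)
Conditions: LiHMDS, THF, −78 °C; (±)-trans-2-(phenylsulfonyl)-3-phenyloxaziridine, −78 °C; aq. NH4Cl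
Reagents that add atoms: trans-2-(phenylsulfonyl)-3-phenyloxaziridine, O=S(=O)(N1OC1c1ccccc1)c1ccccc1
Why: Davis α-hydroxylation of the lactone enolate trans to the β-methyl group; the configuration of this carbinol is irrelevant because it becomes an enolate carbon in step 18.

Step 16
Reactants: 25 (3R,4S)-3-hydroxy-4-methyldihydrofuran-2(3H)-one
Product: 26 (3R,4S)-3-[(2-methoxypropan-2-yl)oxy]-4-methyldihydrofuran-2(3H)-one
Conditions: 2-methoxypropene, PPTS (cat.), CH2Cl2, 0 °C
Reagents that add atoms: 2-methoxypropene, C=C(C)OC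
Why: Acid-catalysed addition of the alcohol to the enol ether gives the achiral, base-stable and chelating MOP ketal.

Step 17
Reactants: 27 tert-butyldiphenyl(prop-2-yn-1-yloxy)silane
Product: 29 (E)-tert-butyl{[2-(iodomethylidene)but-3-en-1-yl]oxy}diphenylsilane, via dienylcopper 28 (not isolated)
Conditions: CH2=CHMgBr, CuBr·SMe2, Et2O, −45 °C; 27, −45 → −25 °C; I2, −78 → 0 °C
Reagents that add atoms: vinylmagnesium bromide, C=C[Mg]Br; iodine, II
Why: Normant syn-carbocupration of the terminal alkyne should place vinyl on the internal carbon and copper on the terminal carbon, cis to each other, and iodinolysis with retention gives the iodo diene in which iodine (the future C7 position) is cis to the C4 vinyl group.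

Step 18
Reactants: 26 MOP-protected hydroxy lactone; 22 acetonide C9 aldehyde
Product: 32 TES-protected aldol adduct (C8 quaternary with OMOP, C9–OTES; C8, C9, C17 as in the target), via lithium enolate 30 (not isolated), via lithium aldolate 31 (not isolated)
Conditions: LiHMDS, THF, −78 °C; 22, −78 °C; TESCl, HMPA, −78 → 0 °C
Reagents that add atoms: chlorotriethylsilane, CC[Si](Cl)(CC)CC
Why: Aldol addition of a cyclic α-alkoxy lactone enolate, where the aldehyde should approach anti to the β-methyl group (sets C8) and the Zimmerman–Traxler chair of an enolate whose alkoxy group is cis to OLi gives the 8,9-syn relationship, which corresponds to the anti-Felkin aldehyde face usually taken by such Z(O)-type enolates; silylation in situ blocks retro-aldol.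

Step 19
Reactants: 29 (E)-iodo diene; 32 TES-protected aldol adduct
Product: 34 hydroxy dienone (C7 ketone, C19 primary alcohol; in equilibrium with its lactol), via dienyllithium 33 (not isolated)
Conditions: t-BuLi (2.0 equiv), Et2O, −78 °C; 32 in THF, −78 → −40 °C; aq. NH4Cl
Reagents that add atoms: none
Why: Iodine–lithium exchange with retention of alkene geometry and mono-addition of the vinyllithium to the hindered lactone carbonyl (C6–C7 bond), the lithium hemiketal not collapsing before quench.

Step 20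
Reactants: 34 hydroxy dienone
Product: 35 diol (C7–OH 7S, C19–OH)
Conditions: Zn(BH4)2, Et2O, −30 °C
Reagents that add atoms: none
Why: Cram-chelate 1,2-reduction, in which zinc bridges the C7 carbonyl and the C8 ketal oxygen and hydride should enter from the face of the smaller C17 branch, anti to the C9 branch, giving the 7,8-anti relationship.

Step 21
Reactants: 35 diol
Product: 37 γ-lactone (O7–C19) with OMOP at C8, OTES at C9, acetonide and TBDPS ether, via lactol 36 (not isolated)
Conditions: TEMPO (20 mol%), PhI(OAc)2 (2.5 equiv), NaHCO3, CH2Cl2, rt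
Reagents that add atoms: none
Why: Chemoselective TEMPO oxidation of the primary alcohol of a 1,4-diol, whose aldehyde is trapped by the C7 hydroxyl as a lactol and oxidised on to the γ-lactone.

Step 22
Reactants: 37 protected γ-lactone
Product: 38 tetraol (C2, C8, C9, C14 hydroxyls free; C16 OTBDPS)
Conditions: AcOH/THF/H2O 3:1:1, 40 °C
Reagents that add atoms: none
Why: Mild acid hydrolysis should remove the MOP ketal, the TES ether and the strained anti-acetonide while the TBDPS ether and the lactone stay.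

Step 23
Reactants: 38 tetraol
Product: 39 2,9,14-triacetate diene (C8 tertiary OH free)
Conditions: Ac2O, pyridine, DMAP (cat.), CH2Cl2, 0 °C → rt
Reagents that add atoms: acetic anhydride, CC(=O)OC(C)=O
Why: DMAP-catalysed acetylation of the three secondary hydroxyls, the tertiary C8 hydroxyl being too hindered to react under these conditions.

Step 24
Reactants: 39 triacetate diene
Product: 40 16-O-TBDPS ether of the target (ten-membered ring closed, 3Z)
Conditions: Hoveyda–Grubbs II (15 mol%), toluene (1 mM), 80 °C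
Reagents that add atoms: none
Why: Ring-closing metathesis between the C2 vinyl group and the terminal alkene of the 1,3-diene forms C3=C4, and the ten-membered ring should enforce the Z geometry; the trisubstituted C5=C6 and C11=C12 alkenes are too hindered to take part.

Step 25
Reactants: 40 TBDPS ether of the target
Product: 41 target (CNP0215504.2)
Conditions: HF·pyridine, pyridine/THF, 0 °C → rt
Reagents that add atoms: none
Why: Buffered fluoride cleavage of the primary silyl ether under weakly acidic conditions, which should leave the three acetates, the lactone and the tertiary alcohol untouched and disfavour acetyl migration.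

## Compound list

1 | (Z)-but-2-ene-1,4-diol | OC/C=C\CO | starting material
2 | (Z)-4-[(tert-butyldimethylsilyl)oxy]but-2-en-1-ol | CC(C)(C)[Si](C)(C)OC/C=C\CO | intermediate
3 | (S)-malic acid | OC(=O)C[C@H](O)C(=O)O | starting material
4 | O-trifluoroacetyl (S)-malic anhydride (not isolated) | O=C1C[C@H](OC(=O)C(F)(F)F)C(=O)O1 | intermediate
5 | (S)-4-(benzyloxy)-3-hydroxy-4-oxobutanoic acid | OC(=O)C[C@H](O)C(=O)OCc1ccccc1 | intermediate
6 | 1-benzyl 4-[(Z)-4-(TBSO)but-2-en-1-yl] (S)-2-hydroxybutanedioate | CC(C)(C)[Si](C)(C)OC/C=C\COC(=O)C[C@H](O)C(=O)OCc1ccccc1 | intermediate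
7 | dilithium alkoxide enolate of 6 (not isolated) | [Li+].[Li+].CC(C)(C)[Si](C)(C)OC/C=C\CO/C([O-])=C/[C@H]([O-])C(=O)OCc1ccccc1 | intermediate
8 | 1-benzyl 4-[(Z)-4-(TBSO)but-2-en-1-yl] (2S,3R)-2-hydroxy-3-methylbutanedioate | CC(C)(C)[Si](C)(C)OC/C=C\COC(=O)[C@H](C)[C@H](O)C(=O)OCc1ccccc1 | intermediate
9 | dilithium alkoxide enolate of 8 (not isolated) | [Li+].[Li+].CC(C)(C)[Si](C)(C)OC/C=C\CO/C([O-])=C(\C)[C@H]([O-])C(=O)OCc1ccccc1 | intermediate
10 | (2R,3S)-4-(benzyloxy)-2-[(2S)-1-(TBSO)but-3-en-2-yl]-3-hydroxy-2-methyl-4-oxobutanoic acid | C=C[C@H](CO[Si](C)(C)C(C)(C)C)[C@@](C)(C(=O)O)[C@H](O)C(=O)OCc1ccccc1 | intermediate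
11 | benzyl 2-tert-butyl-5-[(2S)-1-(TBSO)but-3-en-2-yl]-5-methyl-6-oxo-1,3-dioxane-4-carboxylate (all-equatorial, methyl axial) | C=C[C@H](CO[Si](C)(C)C(C)(C)C)[C@@]1(C)C(=O)O[C@H](C(C)(C)C)O[C@@H]1C(=O)OCc1ccccc1 | intermediate
12 | benzyl 2-tert-butyl-5-[(2S)-1-(TBSO)-3-oxobutan-2-yl]-5-methyl-6-oxo-1,3-dioxane-4-carboxylate | CC(=O)[C@H](CO[Si](C)(C)C(C)(C)C)[C@@]1(C)C(=O)O[C@H](C(C)(C)C)O[C@@H]1C(=O)OCc1ccccc1 | intermediate
13 | 2-tert-butyl-5-[(2S)-1-(TBSO)-3-oxobutan-2-yl]-5-methyl-6-oxo-1,3-dioxane-4-carboxylic acid | CC(=O)[C@H](CO[Si](C)(C)C(C)(C)C)[C@@]1(C)C(=O)O[C@H](C(C)(C)C)O[C@@H]1C(=O)O | intermediate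
14 | vinyltriphenylphosphonium bromide | C=C[P+](c1ccccc1)(c1ccccc1)c1ccccc1.[Br-] | starting material
15 | phosphonium ylide at C12 with axial C13 chain on the dioxanone (not isolated) | CC(=O)[C@H](CO[Si](C)(C)C(C)(C)C)[C@@]1(C)C(=O)O[C@H](C(C)(C)C)O[C@H]1CC=P(c1ccccc1)(c1ccccc1)c1ccccc1 | intermediate
16 | cis-fused 2-tert-butyl-1,3-dioxan-4-one/cyclohexene bicycle (C1 R, C10 S, C14 S; C10 CH2OTBS) | CC(C)(C)[Si](C)(C)OC[C@H]2C(C)=CC[C@H](O[C@@H](C(C)(C)C)OC3=O)[C@]32C | intermediate
17 | bromomagnesium hemiketal from vinyl addition to 16 (not isolated) | CC(C)(C)[Si](C)(C)OC[C@H]2C(C)=CC[C@H](O[C@@H](C(C)(C)C)OC3(C=C)O[Mg]Br)[C@]32C | intermediate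
18 | 1-[(1R,2S,6S)-2-(TBSO-methyl)-6-hydroxy-1,3-dimethylcyclohex-3-en-1-yl]prop-2-en-1-one | CC(C)(C)[Si](C)(C)OC[C@H]1C(C)=CC[C@H](O)[C@]1(C)C(=O)C=C | intermediate
19 | (1S)-1-[(1R,2S,6S)-2-(TBSO-methyl)-6-hydroxy-1,3-dimethylcyclohex-3-en-1-yl]prop-2-en-1-ol | CC(C)(C)[Si](C)(C)OC[C@H]1C(C)=CC[C@H](O)[C@]1(C)[C@@H](O)C=C | intermediate
20 | O2,O14-acetonide of 19 | CC(C)(C)[Si](C)(C)OC[C@H]1C(C)=CC[C@@H]2OC(C)(C)O[C@@H](C=C)[C@]12C | intermediate
21 | acetonide C9 primary alcohol | OC[C@H]1C(C)=CC[C@@H]2OC(C)(C)O[C@@H](C=C)[C@]12C | intermediate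
22 | acetonide C9 aldehyde | O=C[C@H]1C(C)=CC[C@@H]2OC(C)(C)O[C@@H](C=C)[C@]12C | intermediate
23 | (R)-4-methyldihydrofuran-2(3H)-one | O=C1OC[C@H](C)C1 | starting material
24 | lithium enolate of 23 (not isolated) | [Li+].[O-]C1=C[C@@H](C)CO1 | intermediate
25 | (3R,4S)-3-hydroxy-4-methyldihydrofuran-2(3H)-one | O=C1OC[C@H](C)[C@H]1O | intermediate
26 | (3R,4S)-3-[(2-methoxypropan-2-yl)oxy]-4-methyldihydrofuran-2(3H)-one | O=C1OC[C@H](C)[C@H]1OC(C)(C)OC | intermediate
27 | tert-butyldiphenyl(prop-2-yn-1-yloxy)silane | C#CCO[Si](c1ccccc1)(c1ccccc1)C(C)(C)C | starting material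
28 | (E)-[2-(TBDPSO-methyl)buta-1,3-dien-1-yl]copper (not isolated) | [Cu]/C=C(\C=C)CO[Si](c1ccccc1)(c1ccccc1)C(C)(C)C | intermediate
29 | (E)-tert-butyl{[2-(iodomethylidene)but-3-en-1-yl]oxy}diphenylsilane | I/C=C(\C=C)CO[Si](c1ccccc1)(c1ccccc1)C(C)(C)C | intermediate
30 | lithium enolate of 26 (not isolated) | [Li+].[O-]C1=C(OC(C)(C)OC)[C@@H](C)CO1 | intermediate
31 | lithium aldolate from 30 and 22 (not isolated) | [Li+].O=C1OC[C@H](C)[C@@]1(OC(C)(C)OC)[C@@H]([O-])[C@H]1C(C)=CC[C@@H]2OC(C)(C)O[C@@H](C=C)[C@]12C | intermediate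
32 | TES-protected aldol adduct (lactone C7=O, C8 OMOP, C9 OTES; stereocentres as in the target) | O=C1OC[C@H](C)[C@@]1(OC(C)(C)OC)[C@@H](O[Si](CC)(CC)CC)[C@H]1C(C)=CC[C@@H]2OC(C)(C)O[C@@H](C=C)[C@]12C | intermediate
33 | (E)-[2-(TBDPSO-methyl)buta-1,3-dien-1-yl]lithium (not isolated) | [Li]/C=C(\C=C)CO[Si](c1ccccc1)(c1ccccc1)C(C)(C)C | intermediate
34 | hydroxy dienone (C7 ketone, C19 CH2OH, C8 OMOP, C9 OTES) | OC[C@H](C)[C@](OC(C)(C)OC)(C(=O)/C=C(\C=C)CO[Si](c1ccccc1)(c1ccccc1)C(C)(C)C)[C@@H](O[Si](CC)(CC)CC)[C@H]1C(C)=CC[C@@H]2OC(C)(C)O[C@@H](C=C)[C@]12C | intermediate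
35 | C7,C19-diol (7S) | OC[C@H](C)[C@](OC(C)(C)OC)([C@@H](O)/C=C(\C=C)CO[Si](c1ccccc1)(c1ccccc1)C(C)(C)C)[C@@H](O[Si](CC)(CC)CC)[C@H]1C(C)=CC[C@@H]2OC(C)(C)O[C@@H](C=C)[C@]12C | intermediate
36 | C19 lactol (not isolated) | C=C\C(CO[Si](c1ccccc1)(c1ccccc1)C(C)(C)C)=C/[C@@H]1OC(O)[C@H](C)[C@@]1(OC(C)(C)OC)[C@@H](O[Si](CC)(CC)CC)[C@H]1C(C)=CC[C@@H]2OC(C)(C)O[C@@H](C=C)[C@]12C | intermediate
37 | protected γ-lactone (O7–C19; C8 OMOP, C9 OTES, O2/O14 acetonide, C16 OTBDPS) | C=C\C(CO[Si](c1ccccc1)(c1ccccc1)C(C)(C)C)=C/[C@@H]1OC(=O)[C@H](C)[C@@]1(OC(C)(C)OC)[C@@H](O[Si](CC)(CC)CC)[C@H]1C(C)=CC[C@@H]2OC(C)(C)O[C@@H](C=C)[C@]12C | intermediate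
38 | tetraol (C2, C8, C9, C14 OH; C16 OTBDPS) | C=C\C(CO[Si](c1ccccc1)(c1ccccc1)C(C)(C)C)=C/[C@@H]1OC(=O)[C@H](C)[C@@]1(O)[C@@H](O)[C@H]1C(C)=CC[C@H](O)[C@]1(C)[C@@H](O)C=C | intermediate
39 | 2,9,14-triacetate diene | C=C\C(CO[Si](c1ccccc1)(c1ccccc1)C(C)(C)C)=C/[C@@H]1OC(=O)[C@H](C)[C@@]1(O)[C@@H](OC(C)=O)[C@H]1C(C)=CC[C@H](OC(C)=O)[C@]1(C)[C@@H](OC(C)=O)C=C | intermediate
40 | 16-O-TBDPS ether of the target | CC(=O)O[C@H]1/C=C\C(CO[Si](c2ccccc2)(c2ccccc2)C(C)(C)C)=C/[C@@H]2OC(=O)[C@H](C)[C@@]2(O)[C@@H](OC(C)=O)[C@H]2C(C)=CC[C@H](OC(C)=O)[C@]12C | intermediate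
41 | CNP0215504.2 (1R,2S,3Z,5E,7S,8S,9S,10S,14S,17R) | CC(=O)O[C@H]1/C=C\C(CO)=C/[C@@H]2OC(=O)[C@H](C)[C@@]2(O)[C@@H](OC(C)=O)[C@H]2C(C)=CC[C@H](OC(C)=O)[C@]12C | target

## Summary

Total step count: 25. Longest linear sequence: 21 steps (steps 2–14 and 18–25, from (S)-malic acid).

Steps most likely to fail:

1. Step 9 (proposed new method). The carboxylate may add as an O-nucleophile to the vinylphosphonium salt, the ylide may be protonated before it reaches the ketone, or the radical may be attacked equatorially and give the trans-fused C14 epimer. The fallback uses known reactions, sets out from 13 and returns at 16. Photoredox decarboxylative allylation of 13 with allyl phenyl sulfone (same axial radical attack at C14) should give the allyl ketone F1. Wittig methylenation of the C11 ketone with Ph3P=CH2 should give the diene F2. Ring-closing metathesis (Grubbs II) of the allyl and isopropenyl groups then closes the trisubstituted cyclohexene to 16.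

2. Step 24. The hindered C2 vinyl group may fail to engage, so that cross-metathesis oligomers form, or the new alkene may scramble to E. The fallback sets out from 37 and returns at 40: the ring is closed while O2 and O14 are still tied in the 1,3-dioxane, which holds the C2 vinyl group over the diene arm, using a Z-selective Mo alkylidene; this should give the macrocyclic acetonide F7. Acid hydrolysis as in step 22 gives the macrocyclic tetraol F8, and acetylation as in step 23 gives 40.

3. Step 18. The hindered enolate may enolise the α-branched β,γ-unsaturated aldehyde instead of adding, the aldolate may revert before silylation, or addition may occur on the Felkin face and give the C9 epimer. The fallback sets out from 22 and returns at 32, setting C9 by hydride instead. Pinnick oxidation of 22 gives the carboxylic acid F3, and carbonyldiimidazole gives the acyl imidazole F4. C-acylation of lithium enolate 30 with F4 (anti to the β-methyl group) gives the β-keto lactone F5. Felkin–Anh reduction with L-Selectride, hydride anti to C1, should give the 9S alcohol F6, and silylation with TESCl gives 32.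

Further compounds
F1 | step 9 | allyl ketone: 6-allyl-2-tert-butyl-5-[(2S)-1-(TBSO)-3-oxobutan-2-yl]-5-methyl-1,3-dioxan-4-one (allyl axial) | CC(=O)[C@H](CO[Si](C)(C)C(C)(C)C)[C@@]1(C)C(=O)O[C@H](C(C)(C)C)O[C@H]1CC=C
F2 | step 9 | diene: 6-allyl-2-tert-butyl-5-[(2S)-1-(TBSO)-3-methylbut-3-en-2-yl]-5-methyl-1,3-dioxan-4-one | CC(=C)[C@H](CO[Si](C)(C)C(C)(C)C)[C@@]1(C)C(=O)O[C@H](C(C)(C)C)O[C@H]1CC=C
F3 | step 18 | acetonide C9 carboxylic acid | O=C(O)[C@H]1C(C)=CC[C@@H]2OC(C)(C)O[C@@H](C=C)[C@]12C
F4 | step 18 | acyl imidazole of F3 | O=C([C@H]1C(C)=CC[C@@H]2OC(C)(C)O[C@@H](C=C)[C@]12C)n1ccnc1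
F5 | step 18 | β-keto lactone (C9 ketone, C8 OMOP) | O=C1OC[C@H](C)[C@@]1(OC(C)(C)OC)C(=O)[C@H]1C(C)=CC[C@@H]2OC(C)(C)O[C@@H](C=C)[C@]12C
F6 | step 18 | free aldol (C9–OH, 9S) | O=C1OC[C@H](C)[C@@]1(OC(C)(C)OC)[C@@H](O)[C@H]1C(C)=CC[C@@H]2OC(C)(C)O[C@@H](C=C)[C@]12C
F7 | step 24 | macrocyclic acetonide (C8 OMOP, C9 OTES, C16 OTBDPS) | CC1(C)O[C@H]2/C=C\C(CO[Si](c3ccccc3)(c3ccccc3)C(C)(C)C)=C/[C@@H]3OC(=O)[C@H](C)[C@@]3(OC(C)(C)OC)[C@@H](O[Si](CC)(CC)CC)[C@H]3C(C)=CC[C@H](O1)[C@]23C
F8 | step 24 | macrocyclic tetraol (C16 OTBDPS) | O[C@H]1/C=C\C(CO[Si](c2ccccc2)(c2ccccc2)C(C)(C)C)=C/[C@@H]2OC(=O)[C@H](C)[C@@]2(O)[C@@H](O)[C@H]2C(C)=CC[C@H](O)[C@]12C
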